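## The problem

Compound 16 is a flavone: a chromen-4-one, rings A and C, joined through C2 to a 2,4-dimethoxyphenyl ring B, with seven methoxyl groups at C3, C5, C6, C7, C8, C2' and C4'. It has no stereocentre, so the whole difficulty lies in the substitution pattern. Ring A is hexasubstituted, with four methoxyls, the ring oxygen O1 on C8a and the carbonyl carbon C4 on C4a, so a classical acylation would have to enter a position flanked on both sides under Lewis acids that threaten the neighbouring ethers. The C3 methoxyl is not delivered by ordinary flavone syntheses and is best carried in on the three-carbon chain. The groups at risk are the methyl ethers, above all the C5 methoxyl peri to the carbonyl, which Lewis acids and HX cleave easily; a free phenol on the tetra-oxygenated ring A is also oxidised readily to a quinone, and C3' and C5' of ring B are open to electrophilic halogen. The enabling feature is that C4a and C8a are neighbours, one bearing carbon and the other oxygen, while C5 to C8 all bear the same group. The C4a–C8a pair is therefore the formal triple bond of 3,4,5,6-tetramethoxybenzyne 14, which has a mirror plane through that bond, so a carboxylic acid can be inserted across it with no regiochemical question.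

## Retrosynthesis

**Ring C (O1–C2).** The last bond cut is O1–C2, which opens 16 to the 2'-hydroxychalcone 15, two hydrogens richer. Cutting C2–C1' instead would demand a hindered aryl–aryl coupling at C2 after rings A and C are complete. Cutting the C3–O bond would mean oxygenating C3 late. In 15 the C3 methoxyl is already the α-methoxyl of the enone, and the ring A phenol is placed to form a six-membered ring with C-β. The forward reaction must close 6-endo and remove two hydrogens without halogenating ring B or cleaving the C5 methoxyl.

**Ring A to chain (C4–C4a and O1–C8a together).** Chalcone 15 is cut at both bonds that tie the chain to ring A, giving aryne 14 and (Z)-3-(2,4-dimethoxyphenyl)-2-methoxyprop-2-enoic acid 13. Aryne 14 is released from silyl triflate 9. The neighbouring cut, C4–C4a alone, would be an ortho-acylation of phenol 4 with a Lewis acid sitting next to four methoxyls. The double cut splits 15 into a C10 and a C12 half and places the ketone without any electrophilic substitution. The forward reaction needs O-arylation of the carboxylate and then acyl transfer to the ortho carbanion before that carbanion is protonated.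

**Acid 13 (Cα=Cβ).** The double bond is cut to 2,4-dimethoxybenzaldehyde 10 and methyl methoxyacetate 11, with methyl ester 12 as the intermediate. Both are simple and carry all ring B oxygens and the future C3 methoxyl. The condensation must give the Z isomer, with the aryl group trans to the carboxyl group, which is the thermodynamic one.

**Silyl triflate 9 (C–Si, O–S, C–Br, C–O).** The C–Si bond is traced to an O-to-C silyl shift in aryllithium 7, which gives phenoxide 8 for triflation. Aryllithium 7 comes from silyl ether 6, and 6 from bromophenol 5. The bromine is placed on the single free carbon of 2,3,4,5-tetramethoxyphenol 4. Phenol 4 comes from 1,2,3,4-tetramethoxybenzene 1 through aryllithium 2 and boronate 3, followed by oxidation. Each step has only one possible site.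

## Roads not taken

Alternative 1: Ring B is cut at C1'–C2' and C5'–C6' and built by a Diels–Alder reaction. The dienophile would be 2-ethynyl-3,5,6,7,8-pentamethoxychromen-4-one A1 and the diene 1,1-dimethoxy-3-(trimethylsilyloxy)buta-1,3-diene A2. Cycloaddition, loss of methanol and desilylation on work-up would give the phenol 2-(4-hydroxy-2-methoxyphenyl)-3,5,6,7,8-pentamethoxychromen-4-one A3, and O-methylation of A3 would finish 16.
- Merits: the polarisation of A2 fixes the 2',4'-oxygen pattern of A3, and the finished ring B never meets an electrophile.
- Weak points: it constructs the one ring that can be bought, as aldehyde 10. The hard part, the hexasubstituted ring A, is left unsolved inside A1, which also needs an alkyne at C2. The alkyne of A1 is only weakly activated, because the C3 methoxyl donates toward C2. A2 is moisture-sensitive, and the methylation of A3 is an added step.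
- Comparison: in one respect this road is better, since ring B never sees iodine, whereas the chosen plan exposes it to catalytic I2 in step 7. Against that the chosen plan sets a purchased ring B, a ring A whose substitution is settled from compound 1, and a shorter sequence.

Alternative 2: The C6–O and C8–O bonds are cut. Morin A4 would be methylated at every hydroxyl except the chelated C5 one to give 2-(2,4-dimethoxyphenyl)-5-hydroxy-3,7-dimethoxychromen-4-one A5. Dibromination of A5 would give 6,8-dibromo-2-(2,4-dimethoxyphenyl)-5-hydroxy-3,7-dimethoxychromen-4-one A6. In the key step A6 would be heated with NaOMe and CuBr in MeOH and DMF to give 2-(2,4-dimethoxyphenyl)-5-hydroxy-3,6,7,8-tetramethoxychromen-4-one A7, and methylation of A7 would finish 16.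
- Merits: the whole skeleton and five of the seven oxygens are bought in A4. The route is about four steps, with no cryogenic or organolithium chemistry.
- Weak points: bromination of A5 must take C6 and C8 but spare C5' and C3' of ring B. A ring B bromide would be methoxylated as well. The double copper-mediated substitution in A6, at two carbons each flanked by two oxygens, competes with hydrodebromination. Both failures give flavones that differ from A7 by one methoxyl and are hard to remove. Hot methoxide can also open the pyranone at C2.
- Comparison: this road is shorter and cheaper than the chosen one, and would be the more economical if the bromination proved selective. Against that the chosen plan sets three things: all four ring A oxygens are present from compound 1, ring B never meets a stoichiometric halogenating agent, and no near-identical by-products can arise.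

Alternative 3: O1–C2 is cut with an iodine placed on C3. The ynone 3-(2,4-dimethoxyphenyl)-1-(2,3,4,5,6-pentamethoxyphenyl)prop-2-yn-1-one A8 would be treated with ICl. ICl activates the alkyne of A8, an ortho methoxyl oxygen attacks the alkyne carbon bearing ring B and chloride removes the methyl group, giving 2-(2,4-dimethoxyphenyl)-3-iodo-5,6,7,8-tetramethoxychromen-4-one A9. The C3 iodide of A9 must then be exchanged for methoxyl.
- Merits: the pentamethoxyphenyl ring of A8 is symmetric, so either ortho methoxyl may close. The cyclisation is mild and convergent, and the C3 iodide of A9 is a handle for analogues.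
- Weak points: ICl is a strong iodinating agent and ring B of A8 is activated. The exchange of the C3 iodide of A9, flanked by the carbonyl and an ortho-substituted aryl group, needs copper-mediated methoxylation under conditions where methoxide can add to C2, or a longer borylation, oxidation and methylation sequence.
- Comparison: regiochemical certainty is equal, since both plans rest on symmetry, and A9 offers C3 variation that the chosen plan does not. The chosen plan brings the C3 methoxyl ready-made in 11 and needs one step after its key step instead of two or more.

Key step: step 6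

Remark on the chemistry: compounds 1, 10 and 11 are taken to be purchasable, and aryne 14 is counted as a discrete intermediate formed and consumed in the flask.

## Route

Step 1
Reactants: 1 1,2,3,4-tetramethoxybenzene
Product: 4 2,3,4,5-tetramethoxyphenol, via aryllithium 2 (not isolated), via dimethyl arylboronate 3 (not isolated)
Conditions: n-BuLi, TMEDA, THF, 0 °C; B(OMe)3, –78 °C to rt; AcOH, 30% H2O2, 0 °C to rt; aq. Na2S2O3
Reagents that add atoms: n-butyllithium, [Li]CCCC; trimethyl borate, COB(OC)OC; hydrogen peroxide, OO
Why: Directed ortho-lithiation, borylation and oxidation of the C–B bond; the two ring hydrogens of 1 are equivalent and each lies next to a methoxyl, so only one aryllithium can form, and the cold oxidation with a reductive quench spares the electron-rich phenol.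

Step 2
Reactants: 4 2,3,4,5-tetramethoxyphenol
Product: 5 2-bromo-3,4,5,6-tetramethoxyphenol
Conditions: NBS (1 equiv), CH2Cl2, –78 to 0 °C, dark
Reagents that add atoms: N-bromosuccinimide, O=C1CCC(=O)N1Br
Why: Electrophilic aromatic bromination of a phenol; C6 is the only unsubstituted ring carbon and is ortho to the hydroxyl, and one equivalent of reagent in a dry non-nucleophilic solvent at low temperature should substitute there before oxidation to a quinone competes.

Step 3
Reactants: 5 2-bromo-3,4,5,6-tetramethoxyphenol
Product: 6 (2-bromo-3,4,5,6-tetramethoxyphenoxy)trimethylsilane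
Conditions: HMDS, THF, reflux; evaporation
Reagents that add atoms: hexamethyldisilazane, C[Si](C)(C)N[Si](C)(C)C
Why: O-silylation of a phenol with a silazane; ammonia is the only by-product, so evaporation leaves the silyl ether ready for the next step.

Step 4
Reactants: 6 (2-bromo-3,4,5,6-tetramethoxyphenoxy)trimethylsilane
Product: 9 2,3,4,5-tetramethoxy-6-(trimethylsilyl)phenyl trifluoromethanesulfonate, via lithiated silyl ether 7 (not isolated), via lithium silylphenoxide 8 (not isolated)
Conditions: n-BuLi, THF, –100 to –80 °C; Tf2O, –100 to –80 °C; aq. NaHCO3
Reagents that add atoms: n-butyllithium, [Li]CCCC; trifluoromethanesulfonic anhydride, O=S(=O)(OS(=O)(=O)C(F)(F)F)C(F)(F)F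
Why: Bromine–lithium exchange, anionic 1,3 O-to-C silyl shift (retro-Brook rearrangement) and O-triflation of the resulting phenoxide; this is the standard entry to ortho-silylaryl triflates, including ones whose silyl and triflate groups are each flanked by a methoxyl.

Step 5
Reactants: 10 2,4-dimethoxybenzaldehyde; 11 methyl methoxyacetate
Product: 13 (Z)-3-(2,4-dimethoxyphenyl)-2-methoxyprop-2-enoic acid, via methyl ester 12 (not isolated)
Conditions: NaOMe, MeOH, 0 °C to reflux; aq. NaOH, reflux; aq. HCl
Reagents that add atoms: sodium hydroxide, [Na+].[OH-]
Why: Aldol condensation of the ester enolate with the aldehyde (Claisen-type, E1cB dehydration) and saponification in the same pot; the reversible addition and elimination should favour the Z alkene with the aryl group trans to the carboxyl group, and methoxide with a methyl ester makes transesterification degenerate.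

Step 6
Reactants: 9 2,3,4,5-tetramethoxy-6-(trimethylsilyl)phenyl trifluoromethanesulfonate; 13 (Z)-3-(2,4-dimethoxyphenyl)-2-methoxyprop-2-enoic acid
Product: 15 (Z)-3-(2,4-dimethoxyphenyl)-1-(2-hydroxy-3,4,5,6-tetramethoxyphenyl)-2-methoxyprop-2-en-1-one, via tetramethoxybenzyne 14 (not isolated)
Conditions: CsF (excess), THF, 125 °C, sealed tube; 9 in slight excess; dilute aq. HCl on work-up
Reagents that add atoms: none
Why: Fluoride attacks silicon of 9 and triflate leaves to give aryne 14; the carboxylate of 13 adds through oxygen to one aryne carbon (O1–C8a), and the ortho aryl anion attacks the adjacent ester carbonyl through a four-membered transition state, so the acyl group moves from oxygen to carbon (C4–C4a) and the phenoxide of 15 is released. The closest known reaction type is the insertion of arynes into the C–O bond of carboxylic acids, which gives ortho-hydroxyaryl ketones from aliphatic and aromatic acids and is also known for α,β-unsaturated acids, where the phenoxide of simple cases can go on to conjugate addition. No ring closes and no stereocentre forms; the Z double bond of 13 is not involved and should be retained. No regioselectivity is needed, because 14 has a mirror plane through the middle of its triple bond and either carbon may become C8a. The selectivity needed is acyl transfer ahead of protonation of the aryl anion, which would stop at the aryl ester stage; it rests on the carbonyl sitting three atoms from the carbanion, on the aprotic medium and high temperature, and on keeping the acid, the only proton donor, as the limiting component. Conjugate addition of the aryl anion to C-β is disfavoured because that carbon is the electron-rich end of an enol ether and bears a donor aryl group, and the same deactivation should keep the phenoxide of 15 from closing onto it.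

Step 7
Reactants: 15 (Z)-3-(2,4-dimethoxyphenyl)-1-(2-hydroxy-3,4,5,6-tetramethoxyphenyl)-2-methoxyprop-2-en-1-one
Product: 16 2-(2,4-dimethoxyphenyl)-3,5,6,7,8-pentamethoxychromen-4-one
Conditions: I2 (10 mol %), DMSO, 130 °C; aq. Na2S2O3
Reagents that add atoms: none
Why: Iodine-catalysed oxidative cyclisation of a 2'-hydroxychalcone in DMSO: the phenol oxygen closes 6-endo onto C-β (O1–C2), iodination α to the ketone and loss of HI give the pyranone, and DMSO reoxidises iodide to I2; the α-methoxyl remains as the C3 methoxyl, and the catalytic loading keeps HI and electrophilic iodine low enough to spare the C5 methoxyl and ring B.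

## Compound list

1 | 1,2,3,4-tetramethoxybenzene | COc1ccc(OC)c(OC)c1OC | starting material
2 | (2,3,4,5-tetramethoxyphenyl)lithium | [Li]c1cc(OC)c(OC)c(OC)c1OC | intermediate (not isolated)
3 | dimethyl (2,3,4,5-tetramethoxyphenyl)boronate | COB(OC)c1cc(OC)c(OC)c(OC)c1OC | intermediate (not isolated)
4 | 2,3,4,5-tetramethoxyphenol | COc1cc(O)c(OC)c(OC)c1OC | intermediate
5 | 2-bromo-3,4,5,6-tetramethoxyphenol | COc1c(O)c(Br)c(OC)c(OC)c1OC | intermediate
6 | (2-bromo-3,4,5,6-tetramethoxyphenoxy)trimethylsilane | COc1c(O[Si](C)(C)C)c(Br)c(OC)c(OC)c1OC | intermediate
7 | [2,3,4,5-tetramethoxy-6-(trimethylsilyloxy)phenyl]lithium | COc1c(O[Si](C)(C)C)c([Li])c(OC)c(OC)c1OC | intermediate (not isolated)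
8 | lithium 2,3,4,5-tetramethoxy-6-(trimethylsilyl)phenoxide | COc1c([O-])c([Si](C)(C)C)c(OC)c(OC)c1OC.[Li+] | intermediate (not isolated)
9 | 2,3,4,5-tetramethoxy-6-(trimethylsilyl)phenyl trifluoromethanesulfonate | COc1c(OC)c(OC)c([Si](C)(C)C)c(OS(=O)(=O)C(F)(F)F)c1OC | intermediate
10 | 2,4-dimethoxybenzaldehyde | COc1ccc(C=O)c(OC)c1 | starting material
11 | methyl methoxyacetate | COCC(=O)OC | starting material
12 | methyl (Z)-3-(2,4-dimethoxyphenyl)-2-methoxyprop-2-enoate | CO/C(=C\c1ccc(OC)cc1OC)C(=O)OC | intermediate (not isolated)
13 | (Z)-3-(2,4-dimethoxyphenyl)-2-methoxyprop-2-enoic acid | CO/C(=C\c1ccc(OC)cc1OC)C(=O)O | intermediate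
14 | 3,4,5,6-tetramethoxybenzyne (1,2-didehydro-3,4,5,6-tetramethoxybenzene) | COC1=C(OC)C(OC)=C(OC)C#C1 | intermediate (not isolated)
15 | (Z)-3-(2,4-dimethoxyphenyl)-1-(2-hydroxy-3,4,5,6-tetramethoxyphenyl)-2-methoxyprop-2-en-1-one | COc1ccc(/C=C(\OC)C(=O)c2c(O)c(OC)c(OC)c(OC)c2OC)c(OC)c1 | intermediate
16 | 2-(2,4-dimethoxyphenyl)-3,5,6,7,8-pentamethoxychromen-4-one | COc1ccc(-c2oc3c(OC)c(OC)c(OC)c(OC)c3c(=O)c2OC)c(OC)c1 | target

## Step count and risks

Total step count: 7. Longest linear sequence: 6 steps (steps 1, 2, 3, 4, 6 and 7, from 1 to 16); the acid branch is one step (step 5).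

**Step 6 (key step).**
- What may go wrong: protonation of the aryl anion before the acyl shift would stop the sequence at the O-aryl ester level. The crowded phenoxide of 15 could be arylated by a second aryne. Release of the aryne from the fully substituted silyl triflate could be slow. Further closure of the phenoxide onto C-β under the hot fluoride conditions is also possible; material that had closed in this way should still be dehydrogenated to 16 under the conditions of step 7.
- Fallback: this abandons the aryne for this bond set. It starts from phenol 4, which is acylated ortho with methoxyacetic acid in BF3·OEt2 (Friedel–Crafts/Fries type, through the boron chelate) to give 1-(2-hydroxy-3,4,5,6-tetramethoxyphenyl)-2-methoxyethan-1-one F1. Claisen–Schmidt condensation of this ketone with aldehyde 10 (KOH, EtOH) returns to the route at 15.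

**Step 2.**
- What may go wrong: oxidation of the tetra-oxygenated phenol by the N-bromo reagent (oxidative demethylation para to the hydroxyl, towards a quinone) may outrun ring substitution.
- Fallback: this avoids electrophilic halogen and also replaces steps 3 and 4. It starts from 4, which is carbamoylated with isopropyl isocyanate and Et3N to 2,3,4,5-tetramethoxyphenyl N-isopropylcarbamate F2. Temporary N-silylation in the flask (TBSOTf, TMEDA), directed ortho-lithiation (n-BuLi, TMEDA, –78 °C) and TMSCl give 2,3,4,5-tetramethoxy-6-(trimethylsilyl)phenyl N-isopropylcarbamate F3. The carbamate is cleaved with DBU and Et2NH in MeCN to 2,3,4,5-tetramethoxy-6-(trimethylsilyl)phenol F4, and triflation with PhNTf2 returns to the route at 9.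

**Step 5.**
- What may go wrong: sluggish addition to the electron-rich aldehyde, incomplete dehydration of the aldol adduct, and incomplete control of the double-bond geometry.
- Fallback: Horner–Wadsworth–Emmons olefination of 10 with methyl 2-(dimethoxyphosphoryl)-2-methoxyacetate (NaH, THF), expected to favour Z ester 12. This is saponified separately (LiOH, THF/H2O) to return at 13; the minor isomer would be removed by crystallisation of the acid.

**Step 7.**
- What may go wrong: electrophilic iodination of ring B at C5', cleavage of the peri C5 methoxyl by HI at 130 °C, or stalling after ring closure without dehydrogenation.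
- Fallback: this separates the two events and avoids iodine. From 15, base-mediated oxa-Michael closure (NaOAc, EtOH, reflux) gives trans-(2RS,3RS)-2-(2,4-dimethoxyphenyl)-3,5,6,7,8-pentamethoxy-2,3-dihydrochromen-4-one F5 as the racemate. Dehydrogenation with DDQ in refluxing dioxane returns to the route at 16.

## Further compounds

F1 | step 6 | 1-(2-hydroxy-3,4,5,6-tetramethoxyphenyl)-2-methoxyethan-1-one | COCC(=O)c1c(O)c(OC)c(OC)c(OC)c1OC
F2 | step 2 | 2,3,4,5-tetramethoxyphenyl N-isopropylcarbamate | COc1cc(OC(=O)NC(C)C)c(OC)c(OC)c1OC
F3 | step 2 | 2,3,4,5-tetramethoxy-6-(trimethylsilyl)phenyl N-isopropylcarbamate | COc1c([Si](C)(C)C)c(OC(=O)NC(C)C)c(OC)c(OC)c1OC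
F4 | step 2 | 2,3,4,5-tetramethoxy-6-(trimethylsilyl)phenol | COc1c([Si](C)(C)C)c(O)c(OC)c(OC)c1OC
F0 | step 5 | none | none
F5 | step 7 | trans-(2RS,3RS)-2-(2,4-dimethoxyphenyl)-3,5,6,7,8-pentamethoxy-2,3-dihydrochromen-4-one (racemic; 2S,3S enantiomer drawn) | COc1ccc([C@@H]2Oc3c(OC)c(OC)c(OC)c(OC)c3C(=O)[C@H]2OC)c(OC)c1
A1 | alternative 1 | 2-ethynyl-3,5,6,7,8-pentamethoxychromen-4-one | C#Cc1oc2c(OC)c(OC)c(OC)c(OC)c2c(=O)c1OC
A2 | alternative 1 | 1,1-dimethoxy-3-(trimethylsilyloxy)buta-1,3-diene | COC(OC)=CC(=C)O[Si](C)(C)C
A3 | alternative 1 | 2-(4-hydroxy-2-methoxyphenyl)-3,5,6,7,8-pentamethoxychromen-4-one | COc1cc(O)ccc1-c1oc2c(OC)c(OC)c(OC)c(OC)c2c(=O)c1OC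
A4 | alternative 2 | morin, 2-(2,4-dihydroxyphenyl)-3,5,7-trihydroxychromen-4-one | Oc1ccc(-c2oc3cc(O)cc(O)c3c(=O)c2O)c(O)c1
A5 | alternative 2 | 2-(2,4-dimethoxyphenyl)-5-hydroxy-3,7-dimethoxychromen-4-one | COc1ccc(-c2oc3cc(OC)cc(O)c3c(=O)c2OC)c(OC)c1
A6 | alternative 2 | 6,8-dibromo-2-(2,4-dimethoxyphenyl)-5-hydroxy-3,7-dimethoxychromen-4-one | COc1ccc(-c2oc3c(Br)c(OC)c(Br)c(O)c3c(=O)c2OC)c(OC)c1
A7 | alternative 2 | 2-(2,4-dimethoxyphenyl)-5-hydroxy-3,6,7,8-tetramethoxychromen-4-one | COc1ccc(-c2oc3c(OC)c(OC)c(OC)c(O)c3c(=O)c2OC)c(OC)c1
A8 | alternative 3 | 3-(2,4-dimethoxyphenyl)-1-(2,3,4,5,6-pentamethoxyphenyl)prop-2-yn-1-one | COc1ccc(C#CC(=O)c2c(OC)c(OC)c(OC)c(OC)c2OC)c(OC)c1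
A9 | alternative 3 | 2-(2,4-dimethoxyphenyl)-3-iodo-5,6,7,8-tetramethoxychromen-4-one | COc1ccc(-c2oc3c(OC)c(OC)c(OC)c(OC)c3c(=O)c2I)c(OC)c1
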